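**Assumption:** the target SMILES has no stereocentres (C2‑symmetric, achiral bis‑quinolone), so "single enantiomer" is moot and there is no stereochemistry to set or protect.

## Retrosynthetic overview
1. The usual disconnection (C3–CH2 bonds: 4‑hydroxy‑1‑methylquinolin‑2‑one + formaldehyde) is avoided; the bridging CH2 is never a site of bond formation.
2. Instead, both C3–C4 bonds are cut at once (two‑directional retro‑Dieckmann), so the bridge CH2 becomes the central carbon of a glutaryl unit in the acyclic bis‑anilide 3.
3. Bis‑anilide 3 is cut at both N–C(=O) bonds into glutaryl chloride 2 and two molecules of methyl N‑methylanthranilate 1.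
4. Ring order: the two benzene rings are bought intact; both pyridone rings are closed last, in the same flask.

## Route

**Step 1**
Reactants: 1, methyl 2‑(methylamino)benzoate (2.2 equiv); 2, glutaryl chloride (pentanedioyl dichloride, 1.0 equiv)
Product: 3, dimethyl 2,2'‑[pentanedioylbis(methylimino)]dibenzoate, i.e. N1,N5‑bis[2‑(methoxycarbonyl)phenyl]‑N1,N5‑dimethylpentanediamide
Conditions: pyridine (3 equiv), DMAP (10 mol %), toluene, 0 → 80 °C, 12 h; aq. HCl / NaHCO3 washes
Reagents that add atoms: none beyond reactants 1 and 2 (2, ClC(=O)CCCC(=O)Cl, supplies the C5 diacyl unit)
Why: Double N‑acylation (Schotten–Baumann type, DMAP‑catalysed) of the only nucleophilic site in 1; a secondary aniline cannot go on to a glutarimide and the methyl esters are inert here; no stereocentre is formed.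

**Step 2**
Reactants: 3
Product: 4, zanthobisquinolone, 3,3'‑methylenebis(4‑hydroxy‑1‑methylquinolin‑2(1H)‑one)
Conditions: KHMDS (4.5 equiv), THF (0.03 M), −78 °C → rt, 3 h; then 1 M HCl to pH 2, filter the precipitate, recrystallise (DMF/EtOH)
Reagents that add atoms: none (2 MeOH are lost)
Why: Two‑directional lactam‑Dieckmann (intramolecular Claisen) condensation: each amide α‑CH2 enolate attacks the ortho methyl ester in a 6‑membered closure, favoured by the N‑methylanilide conformation that holds the acyl chain next to the aryl ring. Each closure is driven by formation of the stabilised 4‑oxido‑2‑quinolone anion, and excess base allows the second α‑deprotonation. The glutaryl central CH2 becomes the methylene bridge; no stereocentre is formed.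

Atom check: 3 (C23H26N2O6) − 2 CH3OH = C21H18N2O4 = 4.

## Compound list
1 | methyl 2‑(methylamino)benzoate (methyl N‑methylanthranilate) | CNc1ccccc1C(=O)OC | starting material
2 | glutaryl chloride (pentanedioyl dichloride) | O=C(Cl)CCCC(=O)Cl | starting material
3 | dimethyl 2,2'‑[pentanedioylbis(methylimino)]dibenzoate | COC(=O)c1ccccc1N(C)C(=O)CCCC(=O)N(C)c1ccccc1C(=O)OC | intermediate
4 | zanthobisquinolone, 3,3'‑methylenebis(4‑hydroxy‑1‑methylquinolin‑2(1H)‑one) | Cn1c(=O)c(Cc2c(O)c3ccccc3n(C)c2=O)c(O)c2ccccc21 | target

## Summary
Total steps: 2. Longest linear sequence: 2.

Most likely failure points (the route has only two steps, so the third entry is a distinct failure mode inside Step 2):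

1. **Step 2, second ring closure stalls.** The second amide enolate must form 1,3 to an existing quinolone enolate, so the reaction may stop at the mono‑cyclised intermediate. Fallback: make the C3–C4 bonds intermolecularly instead. Treat the bis‑lithium enolate of dimethyl glutarate (excess LDA, THF, −78 °C) with 2 equiv of N‑methylisatoic anhydride; C‑acylation at C4, loss of CO2 and lactamisation onto the ester would give 4 in one pot.

2. **Step 2, side reactions.** Released methoxide may cleave the activated N‑aryl amide, or intermolecular Claisen condensation may compete. Fallback: a base‑free thermal two‑directional cyclocondensation of N‑methylaniline with tetraethyl propane‑1,1,3,3‑tetracarboxylate (Ph2O, about 250 °C, loss of 4 EtOH). This forms the N–C2 and C4–C4a bonds instead, but is harsher and may be complicated by lactonisation of the half‑cyclised intermediate.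

3. **Step 1, sluggish bis‑acylation.** The nitrogen of 1 is hindered, deactivated and hydrogen‑bonded to the ester, so the second acylation may be incomplete. Fallback: invert the order. Acylate the more nucleophilic primary amine methyl anthranilate with 2, then N,N'‑dimethylate the bis‑anilide (NaH, MeI, DMF) to reach 3.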